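**Retrosynthetic overview**
- Target ⇒ 4-bromo-5-methylidene butenolide acetate (Br2 addition, then loss of HBr gives the Z-bromomethylidene) ⇒ 4-bromo-5-methyl butenolide acetate (C5 bromination, then loss of HBr).
- Butenolide ring (the only ring, closed in the third step, after the C–C bond and the stereocentre are in place) ⇒ bromolactonisation of a 2-substituted penta-2,3-dienoate.
- (R)-Acetoxy centre ⇒ lipase-catalysed enantioselective acetylation of the racemic α-allenic alcohol.
- Key C–C bond (ring C3 to side-chain C1′) ⇒ intermolecular aldol addition of the lithium allenolate of ethyl pent-2-ynoate to butanal.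

Assumption: the SMILES is read as the (1R)-acetate with a (Z)-bromomethylidene group (exocyclic Br on the side of the ring oxygen); ethyl pent-2-ynoate, butanal, vinyl acetate and Amano lipase PS are taken as commercial.

**Step 1**
Reactants: 1 ethyl pent-2-ynoate; 2 butanal
Product: 5 racemic ethyl 2-(1-hydroxybutyl)penta-2,3-dienoate, via lithium allenolate 3 (not isolated), via lithium aldolate 4 (not isolated)
Conditions: LiN(iPr)2 (1.1 equiv), THF, −78 °C, 30 min; then 2 (1.2 equiv), −78 °C, 1 h; AcOH (1.2 equiv) quench at −78 °C
Reagents that add atoms: none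
Why: γ-Deprotonation of the 2-alkynoate gives a lithium cumulenolate that attacks the aldehyde through its α-carbon (intermolecular aldol addition, kinetic α-selectivity) to give the α-(1-hydroxyalkyl)allenoate; no stereocontrol is needed here, because the carbinol centre is fixed in step 2 and the allene axis is consumed in step 3.

**Step 2**
Reactants: 5 racemic ethyl 2-(1-hydroxybutyl)penta-2,3-dienoate
Product: 6 ethyl 2-[(1R)-1-(acetyloxy)butyl]penta-2,3-dienoate
Conditions: Burkholderia cepacia lipase (Amano lipase PS on Celite), vinyl acetate (3 equiv), MTBE, 30 °C, stopped at about 45% conversion; chromatography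
Reagents that add atoms: vinyl acetate, C=COC(C)=O
Why: Lipase-catalysed enantioselective transesterification (kinetic resolution) should follow the Kazlauskas rule (n-propyl as the medium group, the allenoate carbon as the large group) and acetylate only the (R)-alcohols of both allene diastereomers, which sets the (R) centre of the target; the unreacted (S)-alcohol is removed by chromatography.

**Step 3**
Reactants: 6 ethyl 2-[(1R)-1-(acetyloxy)butyl]penta-2,3-dienoate
Product: 7 (1R)-1-(4-bromo-5-methyl-2-oxo-2,5-dihydrofuran-3-yl)butyl acetate (C5 epimers)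
Conditions: CuBr2 (4 equiv), acetone/H2O 2:1, 65 °C
Reagents that add atoms: CuBr2, Br[Cu]Br; water, O
Why: Bromolactonisation of a 2,3-allenoate (electrophilic halocyclisation): CuBr2 delivers bromine to the central allene carbon, the ester carbonyl oxygen closes onto the terminal allene carbon, and water cleaves the ethoxy group of the resulting alkoxyfuranium ion; the acetate-bearing centre is not involved, and the new C5 centre forms as a mixture that is removed in step 4.

**Step 4**
Reactants: 7 (1R)-1-(4-bromo-5-methyl-2-oxo-2,5-dihydrofuran-3-yl)butyl acetate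
Product: 9 (1R)-1-(4-bromo-5-methylidene-2-oxo-2,5-dihydrofuran-3-yl)butyl acetate, via 5-bromo-5-methyl lactone 8 (not isolated)
Conditions: N-bromosuccinimide (1.05 equiv), AIBN (5 mol %), PhCF3, 80 °C; filter; then Et3N (1.5 equiv), CH2Cl2, 0 °C
Reagents that add atoms: none
Why: Wohl–Ziegler radical bromination takes the tertiary C5–H (allylic and α to the ring oxygen), and the tertiary bromide then loses HBr to Et3N (dehydrobromination) to give the exocyclic methylidene; C1′ carries no acidic hydrogen and keeps its configuration.

**Step 5**
Reactants: 9 (1R)-1-(4-bromo-5-methylidene-2-oxo-2,5-dihydrofuran-3-yl)butyl acetate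
Product: 11 (1R)-1-[(5Z)-4-bromo-5-(bromomethylidene)-2-oxo-2,5-dihydrofuran-3-yl]butyl acetate (CNP0172387.1), via tribromide 10 (not isolated)
Conditions: Br2 (1.05 equiv), CH2Cl2, −20 to 0 °C; then Et3N (1.2 equiv), 0 °C, dark
Reagents that add atoms: bromine, BrBr
Why: Electrophilic addition of Br2 to the electron-rich exocyclic enol-ester double bond, then dehydrobromination, gives the bromomethylidene group; the Z isomer (Br beside the ring oxygen, away from the C4 bromine) is the less strained and expected major product, and any E isomer is removed by chromatography.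

**Compound list**
1 | ethyl pent-2-ynoate | CCC#CC(=O)OCC | starting material
2 | butanal | CCCC=O | starting material
3 | lithium 1-ethoxypenta-1,2,3-trien-1-olate (lithium allenolate of 1) | CC=C=C=C(OCC)O[Li] | intermediate
4 | lithium alkoxide of 5 (lithium aldolate) | CCCC(O[Li])C(C(=O)OCC)=C=CC | intermediate
5 | ethyl 2-(1-hydroxybutyl)penta-2,3-dienoate, racemic, both allene-axis diastereomers | CCCC(O)C(C(=O)OCC)=C=CC | intermediate
6 | ethyl 2-[(1R)-1-(acetyloxy)butyl]penta-2,3-dienoate, mixture at the allene axis | CCC[C@@H](OC(C)=O)C(C(=O)OCC)=C=CC | intermediate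
7 | (1R)-1-(4-bromo-5-methyl-2-oxo-2,5-dihydrofuran-3-yl)butyl acetate, C5 epimers | CCC[C@@H](OC(C)=O)C1=C(Br)C(C)OC1=O | intermediate
8 | (1R)-1-(4,5-dibromo-5-methyl-2-oxo-2,5-dihydrofuran-3-yl)butyl acetate, C5 epimers | CCC[C@@H](OC(C)=O)C1=C(Br)C(C)(Br)OC1=O | intermediate
9 | (1R)-1-(4-bromo-5-methylidene-2-oxo-2,5-dihydrofuran-3-yl)butyl acetate | CCC[C@@H](OC(C)=O)C1=C(Br)C(=C)OC1=O | intermediate
10 | (1R)-1-[4,5-dibromo-5-(bromomethyl)-2-oxo-2,5-dihydrofuran-3-yl]butyl acetate, C5 epimers | CCC[C@@H](OC(C)=O)C1=C(Br)C(Br)(CBr)OC1=O | intermediate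
11 | (1R)-1-[(5Z)-4-bromo-5-(bromomethylidene)-2-oxo-2,5-dihydrofuran-3-yl]butyl acetate (CNP0172387.1) | CCC[C@@H](OC(C)=O)C1=C(Br)/C(=C/Br)OC1=O | target

**Totals**
Total step count: 5. Longest linear sequence: 5 steps (1 → 5 → 6 → 7 → 9 → 11).

**Three steps most likely to fail, with fallbacks**

Step 2 (enzyme selectivity). n-Propyl is a large "medium" group, so the acetate may come out below 98% ee. Fallback: set out from 5 and let the same acylation run on to about 60% conversion, where the slow enantiomer, ethyl 2-[(1S)-1-hydroxybutyl]penta-2,3-dienoate F1, is left essentially enantiopure. After chromatography it is esterified under Mitsunobu conditions (PPh3, diisopropyl azodicarboxylate, AcOH, THF, 0 °C), which inverts the carbinol carbon by SN2 displacement and delivers 6, where the route is rejoined.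

Step 4 (site of hydrogen abstraction). C1′–H is also allylic, and the methylidene product can pick up bromine. Fallback: set out from 7 and deprotonate C5–H with LiN(SiMe3)2 in the presence of Me3SiCl (THF, −78 °C) to give the silyl dienol ether (1R)-1-[4-bromo-5-methyl-2-(trimethylsilyloxy)furan-3-yl]butyl acetate F2. Bromination of this 2-silyloxyfuran with N-bromosuccinimide at −78 °C puts the electrophile at C5 only; the route is rejoined at 8, which is treated with Et3N as before.

Step 5 (E/Z ratio of the bromomethylidene group, and loss of product to bromide or amine). Fallback: set out from 9 and form the bromohydrin with N-bromosuccinimide in acetone/water at 0 °C, that is the pseudo-acid (1R)-1-[4-bromo-5-(bromomethyl)-5-hydroxy-2-oxo-2,5-dihydrofuran-3-yl]butyl acetate F3. Dehydration with P2O5 in CH2Cl2, under acidic equilibrating conditions that favour the Z isomer, arrives directly at 11.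

**Further compounds**
F1 | step 2 | ethyl 2-[(1S)-1-hydroxybutyl]penta-2,3-dienoate | CCC[C@H](O)C(C(=O)OCC)=C=CC
F2 | step 4 | (1R)-1-[4-bromo-5-methyl-2-(trimethylsilyloxy)furan-3-yl]butyl acetate | CCC[C@@H](OC(C)=O)c1c(Br)c(C)oc1O[Si](C)(C)C
F3 | step 5 | (1R)-1-[4-bromo-5-(bromomethyl)-5-hydroxy-2-oxo-2,5-dihydrofuran-3-yl]butyl acetate (C5 epimers) | CCC[C@@H](OC(C)=O)C1=C(Br)C(O)(CBr)OC1=O
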